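The readings were computed from invented constants, noise included.

Start from one equivalent of partner per substrate charged, which is what a full yield of product needs.

| flask | substrate | partner | protic impurity | remark | time |
|---|---|---|---|---|---|
| cedar | 0.055 M | 2 equiv | 0.025 M | run made earlier |  |
| green | 0.030 M | 1.00 equiv | 0.00600 M |  | 2.5 min |
| violet | 0.050 M | 2.00 equiv | 0.0250 M |  | 2.5 min |
| blue | 0.050 M | 0.500 equiv | 0.100 M |  | 2.5 min |
| teal | 0.15 M | 1.30 equiv | 0.0150 M |  | 2.5 min |
| amber | 0.050 M | 2.00 equiv | 0.0400 M |  | 2.5 min |

cedar run (percent of the substrate charged)

| time / s | product / % | substrate / % |
|---|---|---|
| 10.0 | 15 | 35 |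
| 25.0 | 32 | 29 |
| 40.0 | 45 | 29 |
| 60.0 | 57 | 14 |
| 90.0 | 66 | 15 |

(readings scatter by 2 percentage points)

- what was read earlier has a scatter of 2 percentage points, one standard deviation
- a reading or a percentage of product counts all its forms, free or not
- a reading of substrate is of its free form alone
- no earlier run changes the charge of protic impurity; that part of a forecast is a guess

1. the flasks put in order of amount of product, in percent of the substrate charged, best first, at 2.5 min (green / violet / blue / teal / amber)
2. the amount of product, in percent of the substrate charged of the flask you put first, at 2.5 min
3. the amount of product, in percent of the substrate charged of the flask you put last, at 2.5 min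

Cedar reaches 66% of product at 90.0 s, up from 57% at 60.0 s. It reads no partner and never changes the impurity, so any cost of impurity is a guess. Make the bench guess: take impurity off the partner charge, one for one, and divide by the substrate charged. For teal this gives 120%; call this amount, partner charge less impurity per substrate charged, the spare partner. Amber has 120%, violet 150% and green 80.0%.

Between zero and one equivalent of spare partner, partner is the limiting reagent and the spare partner caps product. Green stands there, and it is the most dilute flask, so rank green under amber, teal and violet.

Now find the borders. Above one equivalent the substrate charge caps product, so the subtraction gives no rank for teal, amber and violet at 2.5 min. The zero of the scale is impurity equal to partner charge, a ratio of one. Teal's ratio is 0.0769, but blue's is 4.00, so the subtraction turns negative there. Place blue last and take no number for it from this rule.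

The forecast reads teal > violet > green > amber > blue, with 96% for the first flask and 2.5% for the last, on the ground that “the impurity ties up substrate tightly”. It agrees on blue last but sets green over amber, where the subtraction sets green under.

The flasks give teal > violet > amber > green > blue: teal 84.7%, amber 71.0%, green 45.4%, blue 1.37%.

    2 substrate ⇌ resting dimer, settled at all times (K = 35.0 M⁻¹)
    substrate + partner → product (k = 29.0 M⁻¹ min⁻¹)
    partner + protic impurity → quenched reagent (k = 240 M⁻¹ min⁻¹)
    substrate + product ⇌ idle adduct, settled at all times (K = 15.0 M⁻¹)

Subtract teal's product from its spare partner: 120% less 84.7% leaves 35.3% per substrate charged, and with teal's impurity at 0%, the 27.2% of its own charge that teal's partner keeps at 2.50 min comes to 35.3%. Blue stops at 1.37% mainly because its partner falls: partner stands at 0% by 1.25 min, whereas blue with partner held at its charge gives 55.3% of product. Teal's neighbour, with 0.037 M of impurity, has spare partner 105% and product 78.9%, so 26.5% should remain, and its partner left is 26.5% per substrate charged.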